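Every G charged must stand somewhere, so the readings of G, Q and D in the cedar flask, charged at cG = 0.91 M, leave a gap for L and anything unread. That gap was 68.0 % at 0.250 d and 9.00 % at 3.00 d.

| flask | G | remark | time |
|---|---|---|---|
| cedar | 0.91 M | the very flask that is asked about, followed so far |  |
| flask | 0.91 M |  | 15 d |

cedar run (percent of the G charged)

| time / d | G / % | Q / % | D / % |
|---|---|---|---|
| 0.250 | 26 | 6 | 0 |
| 0.333 | 22 | 7 | 1 |
| 0.500 | 19 | 15 | 5 |
| 0.833 | 10 | 29 | 2 |
| 1.25 | 5 | 45 | 7 |
| 2.08 | 5 | 69 | 9 |
| 3.00 | 1 | 79 | 11 |

(readings scatter by 2 percentage points)

- the state of affairs at 15 d: stopped, and by what, or still going (L counts as not reacted) (it is still moving / all of G has reacted / forward and back rates have come level)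
- part of the G that has turned into other species by 15 d (L does not count)
- how much Q there is at 15 d, in percent of the G charged
- how much D there is at 15 d, in percent of the G charged
- amount of Q if the flask were left three thousand times as long, in percent of the G charged

- percentages count the G that a species holds: one D counts as two
- the numbers in the tables scatter by 2 percentage points (one standard deviation)
- in a conversion L counts as not yet reacted
- a reading or a percentage of Q counts all its forms, free or not
- the reaction counts as stopped when no species that holds the G changes by six tenths of a point or more over the second half of the time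
- a reading of G is of its free form alone

The fall of G from 26 % at 0.250 d to 5 % at 1.25 d put at 0.420 d the clearing time, the time in which the reading of G halves (a first-order half-life). I went no further along the run, since the later readings stand close to the scatter of 2 percentage points.

Then I turned the question round. For G itself still to be changing in the cedar flask at 15 d, G would have to hold about 0.5 point at mid-time, close to the stopping margin, and from 26 % that needs a clearing time of 1.27 d. The reading stands at a third of that, so I committed to a flask stopped with G used up, assuming that L follows G down and that Q and D come to rest with them. This reckoning did not say how the gap would divide.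

The forecast said all of G has reacted, with conversion 100 %, Q 87 %, D 13 % and Q 87 % at long times, since “almost nothing should remain”.

The flask gives all of G has reacted, conversion 100 %, Q 86.3 %, D 7.76 % and Q 86.3 % at long times.

    G ⇌ L (K = 1.50, k = 0.0110 min⁻¹)
    G → Q (k = 2.70 × 10⁻⁴ min⁻¹)
    L → E (k = 0.00200 min⁻¹)
    Q ⇌ E (K = 0.590, k = 4.50 × 10⁻⁴ min⁻¹)
    G + Q → D (k = 0.00170 M⁻¹ min⁻¹)
    J ⇌ Q, rate k6*(cs6 - [Q]) while solid is left; crystals form when [Q] > cs6 (solubility = 0.0910 M, k = 0.0520 min⁻¹)

At 7.50 d the cedar flask held G 0 % and L 0 %, as the clearing time required, but the gap had not closed: E, unread in the cedar run, stood at 5.96 %. The neighbouring flask is the same charge read at 6.0 d. Its earlier mid-time needs a clearing time of 0.482 d for G itself still to be changing, and 0.420 d is shorter, though by a much narrower margin; this speaks of G alone. That flask held G 0 %, L 0 %, Q 86.0 %, D 7.76 % and E 6.19 %. Its Q stood 7 points above the reading of 79 % at 3.00 d, its mid-time.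

(Readings and results are simulated with made-up constants; the scatter is artificial.)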